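**Strategy**

The target is cut at the bond between ring B C-1 (ring B carries OH and the ether oxygen; C-1 lies para to that OH) and the benzylic CH2 of the ethano bridge leading to ring A (the biaryl ring with OH para to the axis). The key step exploits two features: this bridge is saturated, and C-1 can be held as a chloride that outlasts earlier couplings at iodide and bromide. In one pot, 9-BBN adds to a ring A vinyl group and intramolecular B-alkyl Suzuki–Miyaura coupling closes the 16-membered ring at the final oxidation level. The precursor is an open chain of four rings holding the biaryl bond, the other bridge and the ether.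

Key step: step 5

Ring labels: ring A = phenol ring bonded to the biaryl axis para to its OH; ring B = ring with OH and ether oxygen on neighbouring carbons; ring C = 1,4-phenylene ring; ring D = phenol ring with OH ortho to the biaryl axis.

Remark on the chemistry: the target has no stereocentre and no configuration is specified for its biaryl axis, so the axis is carried without stereocontrol; 2-bromo-1-iodo-3-methoxybenzene (5) is taken as a catalogue compound.

**Route**

Step 1
Reactants: 1 5-chloro-2-methoxyphenol; 2 (4-ethenylphenyl)boronic acid
Product: 3 4-chloro-2-(4-ethenylphenoxy)-1-methoxybenzene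
Conditions: Cu(OAc)2 (20 mol %), pyridine, 4 Å molecular sieves, O2 (balloon), CH2Cl2, rt
Reagents that add atoms: none
Why: Chan–Lam oxidative C–O coupling, in which the copper phenoxide is arylated by the boronic acid at room temperature under O2, conditions that leave the aryl chloride and the vinyl group untouched.

Step 2
Reactants: 3 4-chloro-2-(4-ethenylphenoxy)-1-methoxybenzene; 4 9-borabicyclo[3.3.1]nonane (9-BBN); 5 2-bromo-1-iodo-3-methoxybenzene
Product: 7 2-bromo-1-{2-[4-(5-chloro-2-methoxyphenoxy)phenyl]ethyl}-3-methoxybenzene, via alkylborane 6 (not isolated)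
Conditions: 4, THF, 0 °C to rt; then 5, PdCl2(dppf) (5 mol %), aq. NaOH (3 M), THF, rt to 45 °C
Reagents that add atoms: none
Why: Anti-Markovnikov hydroboration of the styrene by 9-BBN followed by B-alkyl Suzuki–Miyaura coupling, in which zerovalent palladium should insert into the C–I bond of 5 much faster than into its doubly flanked C–Br bond or the C–Cl bond, so that the alkyl group enters at C-1 only.

Step 3
Reactants: 7 2-bromo-1-{2-[4-(5-chloro-2-methoxyphenoxy)phenyl]ethyl}-3-methoxybenzene; 8 (2-formyl-4-methoxyphenyl)boronic acid
Product: 9 2'-{2-[4-(5-chloro-2-methoxyphenoxy)phenyl]ethyl}-4,6'-dimethoxy-[1,1'-biphenyl]-2-carbaldehyde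
Conditions: Pd(PPh3)4 (10 mol %), K3PO4, DMF, 100 °C, excess 8
Reagents that add atoms: none
Why: Suzuki–Miyaura biaryl coupling, in which Pd(PPh3)4 should insert into the aryl bromide but not into the electron-rich aryl chloride, while the non-aqueous base limits protodeboronation of the ortho-formyl boronic acid on the way to the tri-ortho-substituted biaryl.

Step 4
Reactants: 9 2'-{2-[4-(5-chloro-2-methoxyphenoxy)phenyl]ethyl}-4,6'-dimethoxy-[1,1'-biphenyl]-2-carbaldehyde
Product: 10 2'-{2-[4-(5-chloro-2-methoxyphenoxy)phenyl]ethyl}-2-ethenyl-4,6'-dimethoxy-1,1'-biphenyl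
Conditions: Ph3PCH3Br, KOtBu, THF, 0 °C to rt
Reagents that add atoms: methyltriphenylphosphonium bromide, C[P+](c1ccccc1)(c1ccccc1)c1ccccc1.[Br-]
Why: Wittig methylenation, in which the non-stabilised ylide should convert the aryl aldehyde, the only electrophile present, into the terminal alkene.

Step 5
Reactants: 10 2'-{2-[4-(5-chloro-2-methoxyphenoxy)phenyl]ethyl}-2-ethenyl-4,6'-dimethoxy-1,1'-biphenyl; 4 9-borabicyclo[3.3.1]nonane (9-BBN)
Product: 12 tri-O-methyl derivative of the target (the target macrocycle with its three OH groups as OMe), via alkylborane 11 (not isolated)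
Conditions: 4 (1.2 equiv), THF, rt to 50 °C; then syringe-pump addition to Pd(OAc)2 (10 mol %), SPhos (20 mol %), K3PO4, 1,4-dioxane/H2O, 90 °C, 2 mM
Reagents that add atoms: none
Why: 9-BBN adds anti-Markovnikov to the ring A vinyl group and puts boron on the terminal carbon; when the resulting borane 11 is fed slowly into the hot catalyst solution, the zerovalent palladium–SPhos complex should insert into the ring B C–Cl bond, the base-activated B-alkyl group transmetalates within the same molecule, and reductive elimination forms the CH2–aryl bond. The closest known reaction type is the B-alkyl Suzuki–Miyaura macrocyclisation, here in its aryl chloride variant with a dialkylbiarylphosphine ligand. The 16-membered ring closes end to end in the reductive elimination from a 17-membered palladacycle and appears directly with a saturated bridge, so no stilbene has to be reduced. No stereocentre is formed, and the biaryl axis is not controlled. The step needs terminal regioselectivity in the hydroboration (secured by the bulk of 9-BBN on a monosubstituted alkene), ring closure in preference to oligomerisation (secured by syringe-pump dilution and by the ortho-biaryl turn and bibenzyl tether that fold the two ends towards each other) and reductive elimination in preference to β-hydride elimination (secured by SPhos). Site selectivity is built in, since the chloride at ring B C-1, para to the ring B methoxy group, is the only carbon–halogen bond left.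

Step 6
Reactants: 12 tri-O-methyl derivative of the target
Product: 13 target
Conditions: BBr3 (6 equiv), CH2Cl2, −78 °C to rt; then H2O
Reagents that add atoms: none
Why: Lewis-acid ether cleavage, in which BBr3 complexes each methoxy oxygen and bromide removes the methyl group by SN2, while the diaryl ether (no sp3 carbon on oxygen) and the two bibenzyl bridges should stay intact.

**Compound list**

1 | 5-chloro-2-methoxyphenol | COc1ccc(Cl)cc1O | starting material
2 | (4-ethenylphenyl)boronic acid | C=Cc1ccc(cc1)B(O)O | starting material
3 | 4-chloro-2-(4-ethenylphenoxy)-1-methoxybenzene | COc1ccc(Cl)cc1Oc1ccc(C=C)cc1 | intermediate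
4 | 9-borabicyclo[3.3.1]nonane (9-BBN) | B1C2CCCC1CCC2 | starting material
5 | 2-bromo-1-iodo-3-methoxybenzene | COc1cccc(I)c1Br | starting material
6 | 9-{2-[4-(5-chloro-2-methoxyphenoxy)phenyl]ethyl}-9-borabicyclo[3.3.1]nonane | COc1ccc(Cl)cc1Oc1ccc(CCB2C3CCCC2CCC3)cc1 | intermediate
7 | 2-bromo-1-{2-[4-(5-chloro-2-methoxyphenoxy)phenyl]ethyl}-3-methoxybenzene | COc1cccc(CCc2ccc(Oc3cc(Cl)ccc3OC)cc2)c1Br | intermediate
8 | (2-formyl-4-methoxyphenyl)boronic acid | COc1ccc(B(O)O)c(C=O)c1 | starting material
9 | 2'-{2-[4-(5-chloro-2-methoxyphenoxy)phenyl]ethyl}-4,6'-dimethoxy-[1,1'-biphenyl]-2-carbaldehyde | COc1ccc(c(C=O)c1)-c1c(OC)cccc1CCc1ccc(Oc2cc(Cl)ccc2OC)cc1 | intermediate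
10 | 2'-{2-[4-(5-chloro-2-methoxyphenoxy)phenyl]ethyl}-2-ethenyl-4,6'-dimethoxy-1,1'-biphenyl | COc1ccc(c(C=C)c1)-c1c(OC)cccc1CCc1ccc(Oc2cc(Cl)ccc2OC)cc1 | intermediate
11 | 9-BBN adduct of 10 (9-borabicyclo[3.3.1]nonan-9-yl group on the terminal carbon of the former vinyl group) | COc1ccc(c(CCB2C3CCCC2CCC3)c1)-c1c(OC)cccc1CCc1ccc(Oc2cc(Cl)ccc2OC)cc1 | intermediate
12 | tri-O-methyl derivative of the target | COc1ccc2c(c1)CCc1ccc(OC)c(c1)Oc1ccc(cc1)CCc1cccc(OC)c1-2 | intermediate
13 | target | Oc1ccc2c(c1)CCc1ccc(O)c(c1)Oc1ccc(cc1)CCc1cccc(O)c1-2 | target

**Step count**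

Total step count: 6. Longest linear sequence: 6 steps (1 → 3 → 7 → 9 → 10 → 12 → 13).

**Steps most likely to fail**

Step 5. Oxidative addition into the electron-rich C–Cl bond may be slow at high dilution. Intermolecular coupling (oligomerisation), β-hydride elimination or protodeboronation of the alkylborane could then outrun ring closure. The fallback forms the same aryl–carbon bond at the alkene oxidation level and sets out from 10. An intramolecular Mizoroki–Heck reaction (Pd2(dba)3, P(t-Bu)3, Cy2NMe, 1,4-dioxane, 110 °C, high dilution) should join the terminal vinyl carbon to ring B C-1 and give the macrocyclic E-stilbene F1. The E-alkene may be less comfortable in the 16-membered ring than the saturated bridge, which is the main uncertainty of this fallback. Hydrogenation of F1 (H2, Pd/C, EtOAc, rt) saturates the bridge and comes back to the route at 12.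

Step 3. Oxidative addition at the doubly ortho-flanked C–Br bond may be slower than protodeboronation of 8, and a more active ligand would risk reaction at the C–Cl bond. The fallback reverses the polarity of the biaryl coupling and sets out from 7. Bromine–lithium exchange (n-BuLi, THF, −78 °C; the aryl chloride should not exchange) gives the aryllithium F2, and ZnCl2 converts it into the arylzinc chloride F3. Negishi coupling of F3 with commercial 2-bromo-5-methoxybenzaldehyde (COc1ccc(Br)c(C=O)c1; Pd(PPh3)4, THF, 60 °C) comes back to the route at 9.

Step 1. The boronic acid may be used up by oxidative homocoupling, protodeboronation or oxidation to the phenol before the phenol is arylated, and the styrene may oligomerise. The fallback makes the ether by nucleophilic aromatic substitution and sets out from 1. Reaction with 4-fluorobenzaldehyde (O=Cc1ccc(F)cc1; K2CO3, DMF, 120 °C) should give 4-(5-chloro-2-methoxyphenoxy)benzaldehyde F4. Wittig methylenation of F4 (Ph3PCH3Br, KOtBu, THF, 0 °C to rt) comes back to the route at 3.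

**Further compounds**

F1 | step 5 | macrocyclic E-stilbene (12 with the ring A–ring B bridge as trans CH=CH) | COc1ccc2c(c1)/C=C/c1ccc(OC)c(c1)Oc1ccc(cc1)CCc1cccc(OC)c1-2
F2 | step 3 | {2-[2-(4-(5-chloro-2-methoxyphenoxy)phenyl)ethyl]-6-methoxyphenyl}lithium | COc1cccc(CCc2ccc(Oc3cc(Cl)ccc3OC)cc2)c1[Li]
F3 | step 3 | {2-[2-(4-(5-chloro-2-methoxyphenoxy)phenyl)ethyl]-6-methoxyphenyl}zinc chloride | COc1cccc(CCc2ccc(Oc3cc(Cl)ccc3OC)cc2)c1[Zn]Cl
F4 | step 1 | 4-(5-chloro-2-methoxyphenoxy)benzaldehyde | COc1ccc(Cl)cc1Oc1ccc(C=O)cc1
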